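## Structural features

The target contains two trans-2,3-diaryl-2,3-dihydrobenzofurans. Ring A (O1, C2, C3, C3a–C7a) carries the formyl group at C5 and a 4-hydroxyphenyl group at C2. Ring B (O1', C2', C3', C3a', C7a') carries a 4-hydroxyphenyl group at C2' and a 3,5-dihydroxyphenyl group at C3'. Ring B is fused to the central benzene ring C, whose C4' is bonded to C3 of ring A. Ring C is therefore a 1,2,3,5-tetrasubstituted arene: the C3 arm on C4', the C3' arm on the adjacent C3a', the ring oxygen on C7a' and a free hydroxyl on C6'. The four stereocentres (2R,3R,2'R,3'R) form two vicinal trans pairs, C2/C3 and C2'/C3', which lie close together because C3 and C3' sit on neighbouring carbons of ring C. Fragile groups are the aryl aldehyde, five oxidisable phenols, and the benzylic C2–O1 and C2'–O1' bonds, which ionise under acid with help from the para-oxygenated aryl groups. The real difficulty is the crowded ortho junction on ring C combined with absolute control of two independent trans pairs. The key step uses the ortho relation of the C3 carbon on C4' and the C3' carbon on C3a', next to the oxygen-bearing C7a': this alkyl/acyl pattern is what an unsymmetrical 3-alkoxybenzyne gives when it inserts into a β-ketoester.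

## Logic of the disconnections

**29 from 28.** The five O–CH3 bonds are cut last. Methyl ethers survive fluoride, organolithium, Grignard, palladium and hydride steps, and one of them can be removed selectively next to a ketone. The forward step must cleave five ethers without ionising C2–O1 or C2'–O1' irreversibly and without harming the aldehyde.

**28 from 27.** The O1–C7a bond is cut. The forward step is an intramolecular displacement of fluoride by the C2 alkoxide, activated by the para formyl group. It leaves C2 and C3 untouched, so both centres must already be correct in 27.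

**27 from 26 from 25.** The acetal is a latent activator: while it is in place the fluoride is inert to enolates and alkoxides. The C2–H bond is then cut, leading back to ketone 25, in which C3 is enolisable. One catalyst-controlled reduction with epimerisation at C3 must therefore set both C2 and C3. The demand is fast C3 exchange and a clear rate difference between the two epimers.

**25 from 22 and 24.** The C3–C3a bond is cut. The forward step is a palladium-catalysed arylation of a benzyl aryl ketone. It joins the whole ring A arene in one step and needs no stereocontrol, because C3 is set afterwards.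

**22 from 20 and 21.** The C2–aryl bond is cut. An N-methoxy-N-methylamide accepts one equivalent of aryl Grignard reagent cleanly; this turns the ester carbon of the key-step product into C2.

**20 from 12 and 17.** The C2'–C3' and O1'–C2' bonds are cut. One carbon (C2' with its aryl group) is delivered by a chiral sulfonium ylide to an ortho-quinone methide generated from 12. This removes ring B and both of its stereocentres at once. The reagent must control the absolute sense, and the trans relation must come from the addition and ring-closure sequence.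

**12 from 11, 10, 9 and 8.** The C–S bond, the carbinol C–H bond, the amide C–N bond and one O–H/O–CH3 exchange are retraced. The amide is installed before the ketone is reduced: an ester arm would lactonise onto the new benzylic alcohol, an amide does not under hydride conditions. The demand on the demethylation is selectivity for the one methoxy group that can chelate with the ketone.

**8 from 5 and 6 (through 7).** The C4'–C3 and C3a'–C3' bonds are cut together. Ring C with its complete substitution pattern and both differentiated arms comes from an aryne and a commercial β-ketoester. The only demand is regiochemistry: the acyl group must end next to the future C7a' oxygen.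

**5 from 3, 2 and 1; 17 from 15 and 16; 15 from 14 and 13; 24 from 23.** These are functional-group preparations of the aryne precursor, the chiral sulfonium salt and the protected aryl bromide from commercial materials.

## Other disconnections considered

**Alternative 1:** The benzene ring of ring A is cut at C3a–C7a, C4–C5 and C6–C7. In the forward direction Cp*RuCl(cod) would join the silyl ynol-ether diyne A1 with 3,3-diethoxyprop-1-yne A2 to give the silylated acetal A3, closing the arene and the dihydrofuran ring together.
- In favour: the cyclotrimerisation is neutral and does not touch C2 or C3. On stereochemical integrity it is better than the chosen plan, which passes through an enolisable ketone and a strong-base ring closure. The bulky silyl group should also steer A2 so that the acetal carbon ends at C5.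
- Against: A1 needs both C2 and C3 set in an open chain, and a sensitive silyl ynol ether on a hindered benzylic alcohol. A3 still needs protodesilylation and acetal hydrolysis. The congested ring C junction is not addressed at all.
- Comparison: structurally the alternative spends its most elaborate step on the least substituted arene. Mechanistically it is cleaner. In step count it should be clearly longer than the chosen route.

**Alternative 2:** Ring B is cut at C2'–C3' and O1'–C2'. In the forward direction Cs2CO3 would convert the bromo sulfone A4 into its ortho-quinone methide, and ylide 19 would add and close the ring to give the bromide A5.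
- In favour: this is the same annulation as step 12, so on ring B stereocontrol and mechanism the two plans are equal. A4 carries no carbonyl arm, so the lactonisation and amide-participation problems of steps 7 and 8 cannot arise; on this point the alternative is better. The bromide of A5 would also allow a convergent union with a ring A fragment.
- Against: the 1,2,3,5 pattern of A4 must be assembled by stepwise substitution of a simple arene. C3 must then be attached at a bromide flanked by the new ring, and ring A still needs its own stereocontrol.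
- Comparison: as a key step it solves ring B only, whereas the aryne insertion delivers ring C with both arms at once. Step economy should be similar or slightly worse.

**Alternative 3:** Ring A is cut at C3–C3a (and O1–C2). In the forward direction the enamine of aldehyde A6 with a diarylprolinol-type amine would add to 1,4-benzoquinone A7, and the hydroquinone hydroxyl would close the lactol A8.
- In favour: C3 would be set directly by the amine catalyst and not through a dynamic kinetic resolution; on this point the alternative is better. A6 would be available from 20 by partial reduction, so the two plans are equal up to ring B.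
- Against: A8 has a hydroxyl where the formyl group belongs and no aryl group on C2. It needs arylation of the lactol carbon with trans selectivity, and a triflation and formylation sequence at C5. The α-aryl aldehyde A6 is hindered, and A7 is an oxidant toward electron-rich arenes.
- Comparison: the bond made is the same as in step 15, but the chosen plan brings in C5 at the correct oxidation level, with the fluoride that closes the ring. The alternative should cost several more steps after its key step.

Key step: step 4

Remark 1: the (2R,5R)-thiolane ylide is taken to give the (2R,3R) ring by analogy with its known sense of benzylidene transfer to aldehydes; if the sense were opposite, the antipodal sulfide from (2R,5R)-hexane-2,5-diol would be used.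

Remark 2: (4-methoxyphenyl)magnesium bromide is used as the commercial THF solution.

Remark 3: compound 25 is formed and used as the mixture of its two epimers at the ketone α-carbon (C3), which interconvert under base.

## Route

Step 1
Reactants: 1 3,5-dimethoxyphenol
Product: 2 2-bromo-3,5-dimethoxyphenol
Conditions: NBS, CH2Cl2, −78 °C → rt
Reagents that add atoms: N-bromosuccinimide, O=C1CCC(=O)N1Br
Why: Electrophilic aromatic bromination; at low temperature in a non-polar solvent the hydrogen-bonded phenol–NBS pair should deliver bromine ortho to the hydroxyl, and any isomer brominated between the two methoxy groups is removed by chromatography.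

Step 2
Reactants: 2 2-bromo-3,5-dimethoxyphenol
Product: 3 (2-bromo-3,5-dimethoxyphenoxy)trimethylsilane
Conditions: HMDS, THF, 70 °C; evaporate
Reagents that add atoms: hexamethyldisilazane, C[Si](C)(C)N[Si](C)(C)C
Why: O-Silylation of a phenol by silyl transfer from HMDS, driven by loss of ammonia; the crude silyl ether is used after evaporation.

Step 3
Reactants: 3 (2-bromo-3,5-dimethoxyphenoxy)trimethylsilane
Product: 5 3,5-dimethoxy-2-(trimethylsilyl)phenyl trifluoromethanesulfonate, via lithium 3,5-dimethoxy-2-(trimethylsilyl)phenoxide 4 (not isolated)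
Conditions: n-BuLi, THF, −100 °C; then Tf2O, −100 °C → rt
Reagents that add atoms: trifluoromethanesulfonic anhydride, O=S(=O)(OS(=O)(=O)C(F)(F)F)C(F)(F)F
Why: Bromine–lithium exchange gives the aryllithium, which undergoes a retro-Brook (1,3 O→C) silyl shift to the phenoxide 4; O-triflation then gives the standard ortho-silylaryl triflate aryne precursor.

Step 4
Reactants: 5 3,5-dimethoxy-2-(trimethylsilyl)phenyl trifluoromethanesulfonate; 6 ethyl 3-(3,5-dimethoxyphenyl)-3-oxopropanoate
Product: 8 ethyl 2-[2-(3,5-dimethoxybenzoyl)-3,5-dimethoxyphenyl]acetate, via 3,5-dimethoxybenzyne 7 (not isolated)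
Conditions: CsF, MeCN, 80 °C (5 in slight excess)
Reagents that add atoms: none
Why: Fluoride attacks silicon of 5 and the aryl anion expels triflate to give 7, while CsF also forms the enolate of 6. The enolate carbon adds to the aryne carbon remote from the flanking methoxy group (future C4'), because that group polarises the strained triple bond inductively and stabilises the aryl anion developing on the carbon next to it (future C3a'). This aryl anion adds to the aryl ketone in a 4-exo-trig sense, and the benzocyclobutenoxide opens by retro-aldol cleavage to the ester enolate, which is protonated; the net result is insertion of the aryne into the CH2–C(=O) bond, forming C4'–C3 and C3a'–C3'. The closest known reaction type is the fluoride-induced acyl-alkylation of arynes with β-ketoesters, which is established for 3-alkoxy- and 3,5-dialkoxybenzynes with this orientation. No ring of the target is closed (the four-membered ring is transient) and no stereocentre is formed. The only selectivity needed is regiochemical, acyl group next to the C7a' oxygen, and it is secured by the methoxy group adjacent to the aryne; dry MeCN limits premature protonation of the aryl anion.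

Step 5
Reactants: 8 ethyl 2-[2-(3,5-dimethoxybenzoyl)-3,5-dimethoxyphenyl]acetate
Product: 9 ethyl 2-[2-(3,5-dimethoxybenzoyl)-3-hydroxy-5-methoxyphenyl]acetate
Conditions: BCl3, CH2Cl2, −78 → 0 °C; aq. NaHCO3
Reagents that add atoms: none
Why: Chelation-controlled Lewis acid ether cleavage: only the methoxy group ortho to the diaryl ketone can form the six-membered boron chelate, so it is cleaved selectively while the other four methyl ethers and the ethyl ester remain.

Step 6
Reactants: 9 ethyl 2-[2-(3,5-dimethoxybenzoyl)-3-hydroxy-5-methoxyphenyl]acetate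
Product: 10 2-[2-(3,5-dimethoxybenzoyl)-3-hydroxy-5-methoxyphenyl]-N-methoxy-N-methylacetamide
Conditions: MeNHOMe·HCl, i-PrMgCl, THF, −20 → 0 °C
Reagents that add atoms: N,O-dimethylhydroxylamine hydrochloride, CNOC.Cl
Why: Ester aminolysis by the magnesium amide of N,O-dimethylhydroxylamine gives the Weinreb amide; the hindered, phenoxide-conjugated diaryl ketone should not compete. The amide arm cannot lactonise onto the benzylic alcohol made in step 7, as the ester would.

Step 7
Reactants: 10 2-[2-(3,5-dimethoxybenzoyl)-3-hydroxy-5-methoxyphenyl]-N-methoxy-N-methylacetamide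
Product: 11 2-[2-[(3,5-dimethoxyphenyl)(hydroxy)methyl]-3-hydroxy-5-methoxyphenyl]-N-methoxy-N-methylacetamide (racemic)
Conditions: NaBH4, THF/MeOH, 0 °C
Reagents that add atoms: none
Why: Borohydride reduction of the diaryl ketone to the ortho-hydroxybenzhydrol; the Weinreb amide is inert to NaBH4, and the low temperature avoids over-reduction through the quinone methide.

Step 8
Reactants: 11 2-[2-[(3,5-dimethoxyphenyl)(hydroxy)methyl]-3-hydroxy-5-methoxyphenyl]-N-methoxy-N-methylacetamide
Product: 12 2-[2-[(3,5-dimethoxyphenyl)(4-methylbenzenesulfonyl)methyl]-3-hydroxy-5-methoxyphenyl]-N-methoxy-N-methylacetamide (racemic)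
Conditions: p-TolSO2H, MgSO4, CH2Cl2, rt
Reagents that add atoms: 4-methylbenzenesulfinic acid, Cc1ccc(cc1)S(=O)O
Why: Acid-promoted SN1-type exchange of the benzylic hydroxyl for sulfinate (S-attack), the usual way to make 2-(sulfonylalkyl)phenols; the cation is stabilised by the ortho-hydroxy and para-methoxy groups. Anhydrous conditions keep any reversible capture by the amide oxygen from ending in hydrolysis.

Step 9
Reactants: 13 (2S,5S)-hexane-2,5-diol
Product: 14 (2S,5S)-hexane-2,5-diyl dimethanesulfonate
Conditions: MsCl, Et3N, CH2Cl2, −20 → 0 °C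
Reagents that add atoms: methanesulfonyl chloride, CS(=O)(=O)Cl
Why: Mesylation of both secondary alcohols with retention, since the C–O bonds are not touched.

Step 10
Reactants: 14 (2S,5S)-hexane-2,5-diyl dimethanesulfonate
Product: 15 (2R,5R)-2,5-dimethylthiolane
Conditions: Na2S·9H2O, DMSO, rt
Reagents that add atoms: sodium sulfide, [Na+].[Na+].[S-2]
Why: Double SN2 thioetherification; each carbon is inverted once, so the (2S,5S)-dimesylate gives the (2R,5R)-thiolane.

Step 11
Reactants: 15 (2R,5R)-2,5-dimethylthiolane; 16 (4-methoxyphenyl)methanol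
Product: 17 (2R,5R)-1-[(4-methoxyphenyl)methyl]-2,5-dimethylthiolan-1-ium tetrafluoroborate
Conditions: HBF4·OEt2, CH2Cl2, 0 °C → rt
Reagents that add atoms: tetrafluoroboric acid (diethyl ether complex), [H+].F[B-](F)(F)F
Why: Acid-mediated S-alkylation of the sulfide by the 4-methoxybenzyl cation; the two faces of sulfur are equivalent in the C2-symmetric thiolane, so a single sulfonium salt forms.

Step 12
Reactants: 12 2-[2-[(3,5-dimethoxyphenyl)(4-methylbenzenesulfonyl)methyl]-3-hydroxy-5-methoxyphenyl]-N-methoxy-N-methylacetamide; 17 (2R,5R)-1-[(4-methoxyphenyl)methyl]-2,5-dimethylthiolan-1-ium tetrafluoroborate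
Product: 20 2-[(2R,3R)-3-(3,5-dimethoxyphenyl)-6-methoxy-2-(4-methoxyphenyl)-2,3-dihydro-1-benzofuran-4-yl]-N-methoxy-N-methylacetamide, via ortho-quinone methide 18 (not isolated), via sulfonium ylide 19 (not isolated)
Conditions: Cs2CO3, CH2Cl2, −20 °C → rt
Reagents that add atoms: none
Why: Cs2CO3 expels sulfinate from the phenoxide of 12 to give 18 and deprotonates 17 to 19; conjugate addition of the ylide carbon to the methide carbon (C3') and 5-exo-tet displacement of the sulfide by the phenoxide, with inversion, give the trans ring, a known [4+1] annulation of sulfur ylides with ortho-quinone methides. The C2-symmetric thiolane shields one face of the ylide, so C2' is set by the reagent and C3' follows from the anti arrangement of the two aryl groups in the betaine; the (2R,3R) sense is assigned as in Remark 1.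

Step 13
Reactants: 20 2-[(2R,3R)-3-(3,5-dimethoxyphenyl)-6-methoxy-2-(4-methoxyphenyl)-2,3-dihydro-1-benzofuran-4-yl]-N-methoxy-N-methylacetamide; 21 (4-methoxyphenyl)magnesium bromide
Product: 22 2-[(2R,3R)-3-(3,5-dimethoxyphenyl)-6-methoxy-2-(4-methoxyphenyl)-2,3-dihydro-1-benzofuran-4-yl]-1-(4-methoxyphenyl)ethan-1-one
Conditions: THF, 0 °C → rt; aq. NH4Cl
Reagents that add atoms: none
Why: Weinreb ketone synthesis: the magnesium chelate of the tetrahedral adduct stops the reaction at one addition and collapses to the benzyl aryl ketone on work-up.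

Step 14
Reactants: 23 3-bromo-4-fluorobenzaldehyde
Product: 24 2-(3-bromo-4-fluorophenyl)-1,3-dioxolane
Conditions: HOCH2CH2OH, TsOH·H2O (cat.), toluene, reflux, Dean–Stark
Reagents that add atoms: ethane-1,2-diol, OCCO
Why: Acetalisation with azeotropic removal of water; the acetal protects the aldehyde from enolates and hydride and switches off activation of the fluoride until step 17.

Step 15
Reactants: 22 2-[(2R,3R)-3-(3,5-dimethoxyphenyl)-6-methoxy-2-(4-methoxyphenyl)-2,3-dihydro-1-benzofuran-4-yl]-1-(4-methoxyphenyl)ethan-1-one; 24 2-(3-bromo-4-fluorophenyl)-1,3-dioxolane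
Product: 25 2-[(2R,3R)-3-(3,5-dimethoxyphenyl)-6-methoxy-2-(4-methoxyphenyl)-2,3-dihydro-1-benzofuran-4-yl]-2-[5-(1,3-dioxolan-2-yl)-2-fluorophenyl]-1-(4-methoxyphenyl)ethan-1-one (both epimers at the new α-carbon)
Conditions: Pd(OAc)2 (cat.), P(t-Bu)3·HBF4 (cat.), NaOt-Bu, toluene, 70 °C
Reagents that add atoms: none
Why: Palladium-catalysed α-arylation of a benzyl aryl ketone: oxidative addition of 24 to zerovalent palladium, enolate transmetalation and C–C reductive elimination form C3–C3a. The product is held as its enolate, which prevents a second arylation, and the unactivated fluoride is not displaced.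

Step 16
Reactants: 25 2-[(2R,3R)-3-(3,5-dimethoxyphenyl)-6-methoxy-2-(4-methoxyphenyl)-2,3-dihydro-1-benzofuran-4-yl]-2-[5-(1,3-dioxolan-2-yl)-2-fluorophenyl]-1-(4-methoxyphenyl)ethan-1-one
Product: 26 (1R,2R)-2-[(2R,3R)-3-(3,5-dimethoxyphenyl)-6-methoxy-2-(4-methoxyphenyl)-2,3-dihydro-1-benzofuran-4-yl]-2-[5-(1,3-dioxolan-2-yl)-2-fluorophenyl]-1-(4-methoxyphenyl)ethan-1-ol
Conditions: RuCl(p-cymene)[(R,R)-TsDPEN] (cat.), HCO2H/Et3N (amine-rich), DMF, 40 °C
Reagents that add atoms: none
Why: Asymmetric transfer hydrogenation with dynamic kinetic resolution: the α-hydrogen, flanked by the carbonyl and two aryl groups, exchanges under the amine base, and the (R,R)-catalyst delivers hydride to the face that gives the (R)-carbinol, as for simple aryl ketones (anisyl group under the cymene ligand). The epimer expected to react faster places the bulky ring C aryl group anti to the incoming hydride, the α-hydrogen toward the crowded N–H/O side of the catalyst and the flat fluoroaryl group beside the anisyl ring, which corresponds to (R) at C3; this relative sense is the least secure prediction of the route.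

Step 17
Reactants: 26 (1R,2R)-2-[(2R,3R)-3-(3,5-dimethoxyphenyl)-6-methoxy-2-(4-methoxyphenyl)-2,3-dihydro-1-benzofuran-4-yl]-2-[5-(1,3-dioxolan-2-yl)-2-fluorophenyl]-1-(4-methoxyphenyl)ethan-1-ol
Product: 27 3-[(1R,2R)-1-[(2R,3R)-3-(3,5-dimethoxyphenyl)-6-methoxy-2-(4-methoxyphenyl)-2,3-dihydro-1-benzofuran-4-yl]-2-hydroxy-2-(4-methoxyphenyl)ethyl]-4-fluorobenzaldehyde
Conditions: 1 M HCl, THF, 0 °C → rt
Reagents that add atoms: water, O
Why: Acetal hydrolysis in dilute aqueous acid, which is many orders of magnitude faster than ionisation of the 4-methoxybenzylic alcohol or of ring B; it unmasks the para-formyl group that activates the fluoride.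

Step 18
Reactants: 27 3-[(1R,2R)-1-[(2R,3R)-3-(3,5-dimethoxyphenyl)-6-methoxy-2-(4-methoxyphenyl)-2,3-dihydro-1-benzofuran-4-yl]-2-hydroxy-2-(4-methoxyphenyl)ethyl]-4-fluorobenzaldehyde
Product: 28 (2R,3R)-3-[(2R,3R)-3-(3,5-dimethoxyphenyl)-6-methoxy-2-(4-methoxyphenyl)-2,3-dihydro-1-benzofuran-4-yl]-2-(4-methoxyphenyl)-2,3-dihydro-1-benzofuran-5-carbaldehyde
Conditions: NaH, THF, 0 °C → rt
Reagents that add atoms: none
Why: Intramolecular nucleophilic aromatic substitution: the alkoxide displaces the fluoride para to the formyl group through a five-membered transition state. Neither the C2–O nor the C3–H bond is broken, so the (1R,2R) alcohol gives the (2R,3R) trans ring with retention at both centres.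

Step 19
Reactants: 28 (2R,3R)-3-[(2R,3R)-3-(3,5-dimethoxyphenyl)-6-methoxy-2-(4-methoxyphenyl)-2,3-dihydro-1-benzofuran-4-yl]-2-(4-methoxyphenyl)-2,3-dihydro-1-benzofuran-5-carbaldehyde
Product: 29 (2R,3R)-3-[(2R,3R)-3-(3,5-dihydroxyphenyl)-6-hydroxy-2-(4-hydroxyphenyl)-2,3-dihydro-1-benzofuran-4-yl]-2-(4-hydroxyphenyl)-2,3-dihydro-1-benzofuran-5-carbaldehyde
Conditions: BBr3 (excess), CH2Cl2, −78 → 0 °C; then MeOH, H2O
Reagents that add atoms: none
Why: Lewis acid cleavage of the five aryl methyl ethers (bromide attacks the methyl of each boron-complexed ether); aryl aldehydes tolerate BBr3 and are returned on aqueous work-up. Any reversible opening of a benzylic C–O bond should reclose to the more stable trans ring, because C3 and C3' are not affected.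

## Compound list

1 | 3,5-dimethoxyphenol | COc1cc(O)cc(OC)c1 | starting material
2 | 2-bromo-3,5-dimethoxyphenol | COc1cc(O)c(Br)c(OC)c1 | intermediate
3 | (2-bromo-3,5-dimethoxyphenoxy)trimethylsilane | COc1cc(O[Si](C)(C)C)c(Br)c(OC)c1 | intermediate
4 | lithium 3,5-dimethoxy-2-(trimethylsilyl)phenoxide | [Li+].[O-]c1cc(OC)cc(OC)c1[Si](C)(C)C | intermediate (not isolated)
5 | 3,5-dimethoxy-2-(trimethylsilyl)phenyl trifluoromethanesulfonate | COc1cc(OC)c([Si](C)(C)C)c(OS(=O)(=O)C(F)(F)F)c1 | intermediate
6 | ethyl 3-(3,5-dimethoxyphenyl)-3-oxopropanoate | CCOC(=O)CC(=O)c1cc(OC)cc(OC)c1 | starting material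
7 | 3,5-dimethoxybenzyne (1,2-didehydro-3,5-dimethoxybenzene) | COC1=CC(OC)=CC#C1 | intermediate (not isolated)
8 | ethyl 2-[2-(3,5-dimethoxybenzoyl)-3,5-dimethoxyphenyl]acetate | CCOC(=O)Cc1cc(OC)cc(OC)c1C(=O)c1cc(OC)cc(OC)c1 | intermediate
9 | ethyl 2-[2-(3,5-dimethoxybenzoyl)-3-hydroxy-5-methoxyphenyl]acetate | CCOC(=O)Cc1cc(OC)cc(O)c1C(=O)c1cc(OC)cc(OC)c1 | intermediate
10 | 2-[2-(3,5-dimethoxybenzoyl)-3-hydroxy-5-methoxyphenyl]-N-methoxy-N-methylacetamide | CON(C)C(=O)Cc1cc(OC)cc(O)c1C(=O)c1cc(OC)cc(OC)c1 | intermediate
11 | 2-[2-[(3,5-dimethoxyphenyl)(hydroxy)methyl]-3-hydroxy-5-methoxyphenyl]-N-methoxy-N-methylacetamide (racemic) | CON(C)C(=O)Cc1cc(OC)cc(O)c1C(O)c1cc(OC)cc(OC)c1 | intermediate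
12 | 2-[2-[(3,5-dimethoxyphenyl)(4-methylbenzenesulfonyl)methyl]-3-hydroxy-5-methoxyphenyl]-N-methoxy-N-methylacetamide (racemic) | CON(C)C(=O)Cc1cc(OC)cc(O)c1C(c1cc(OC)cc(OC)c1)S(=O)(=O)c1ccc(C)cc1 | intermediate
13 | (2S,5S)-hexane-2,5-diol | C[C@H](O)CC[C@H](C)O | starting material
14 | (2S,5S)-hexane-2,5-diyl dimethanesulfonate | C[C@H](OS(C)(=O)=O)CC[C@H](C)OS(C)(=O)=O | intermediate
15 | (2R,5R)-2,5-dimethylthiolane | C[C@@H]1CC[C@@H](C)S1 | intermediate
16 | (4-methoxyphenyl)methanol | COc1ccc(CO)cc1 | starting material
17 | (2R,5R)-1-[(4-methoxyphenyl)methyl]-2,5-dimethylthiolan-1-ium tetrafluoroborate | C[C@@H]1CC[C@@H](C)[S+]1Cc1ccc(OC)cc1.F[B-](F)(F)F | intermediate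
18 | 2-[6-[(3,5-dimethoxyphenyl)methylidene]-3-methoxy-5-oxocyclohexa-1,3-dien-1-yl]-N-methoxy-N-methylacetamide (ortho-quinone methide) | CON(C)C(=O)CC1=CC(OC)=CC(=O)C1=Cc1cc(OC)cc(OC)c1 | intermediate (not isolated)
19 | [(2R,5R)-2,5-dimethylthiolan-1-ium-1-yl](4-methoxyphenyl)methanide (sulfonium ylide) | C[C@@H]1CC[C@@H](C)[S+]1[CH-]c1ccc(OC)cc1 | intermediate (not isolated)
20 | 2-[(2R,3R)-3-(3,5-dimethoxyphenyl)-6-methoxy-2-(4-methoxyphenyl)-2,3-dihydro-1-benzofuran-4-yl]-N-methoxy-N-methylacetamide | CON(C)C(=O)Cc1cc(OC)cc2c1[C@@H](c1cc(OC)cc(OC)c1)[C@H](c1ccc(OC)cc1)O2 | intermediate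
21 | (4-methoxyphenyl)magnesium bromide | COc1ccc([Mg]Br)cc1 | starting material
22 | 2-[(2R,3R)-3-(3,5-dimethoxyphenyl)-6-methoxy-2-(4-methoxyphenyl)-2,3-dihydro-1-benzofuran-4-yl]-1-(4-methoxyphenyl)ethan-1-one | COc1ccc(cc1)C(=O)Cc1cc(OC)cc2c1[C@@H](c1cc(OC)cc(OC)c1)[C@H](c1ccc(OC)cc1)O2 | intermediate
23 | 3-bromo-4-fluorobenzaldehyde | O=Cc1ccc(F)c(Br)c1 | starting material
24 | 2-(3-bromo-4-fluorophenyl)-1,3-dioxolane | Fc1ccc(cc1Br)C1OCCO1 | intermediate
25 | 2-[(2R,3R)-3-(3,5-dimethoxyphenyl)-6-methoxy-2-(4-methoxyphenyl)-2,3-dihydro-1-benzofuran-4-yl]-2-[5-(1,3-dioxolan-2-yl)-2-fluorophenyl]-1-(4-methoxyphenyl)ethan-1-one (both epimers at C2 of the ethanone) | COc1ccc(cc1)C(=O)C(c1cc(ccc1F)C1OCCO1)c1cc(OC)cc2c1[C@@H](c1cc(OC)cc(OC)c1)[C@H](c1ccc(OC)cc1)O2 | intermediate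
26 | (1R,2R)-2-[(2R,3R)-3-(3,5-dimethoxyphenyl)-6-methoxy-2-(4-methoxyphenyl)-2,3-dihydro-1-benzofuran-4-yl]-2-[5-(1,3-dioxolan-2-yl)-2-fluorophenyl]-1-(4-methoxyphenyl)ethan-1-ol | COc1ccc(cc1)[C@H](O)[C@@H](c1cc(ccc1F)C1OCCO1)c1cc(OC)cc2c1[C@@H](c1cc(OC)cc(OC)c1)[C@H](c1ccc(OC)cc1)O2 | intermediate
27 | 3-[(1R,2R)-1-[(2R,3R)-3-(3,5-dimethoxyphenyl)-6-methoxy-2-(4-methoxyphenyl)-2,3-dihydro-1-benzofuran-4-yl]-2-hydroxy-2-(4-methoxyphenyl)ethyl]-4-fluorobenzaldehyde | COc1ccc(cc1)[C@H](O)[C@@H](c1cc(C=O)ccc1F)c1cc(OC)cc2c1[C@@H](c1cc(OC)cc(OC)c1)[C@H](c1ccc(OC)cc1)O2 | intermediate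
28 | (2R,3R)-3-[(2R,3R)-3-(3,5-dimethoxyphenyl)-6-methoxy-2-(4-methoxyphenyl)-2,3-dihydro-1-benzofuran-4-yl]-2-(4-methoxyphenyl)-2,3-dihydro-1-benzofuran-5-carbaldehyde | O=Cc1ccc2c(c1)[C@@H](c1cc(OC)cc3c1[C@@H](c1cc(OC)cc(OC)c1)[C@H](c1ccc(OC)cc1)O3)[C@H](c1ccc(OC)cc1)O2 | intermediate
29 | (2R,3R)-3-[(2R,3R)-3-(3,5-dihydroxyphenyl)-6-hydroxy-2-(4-hydroxyphenyl)-2,3-dihydro-1-benzofuran-4-yl]-2-(4-hydroxyphenyl)-2,3-dihydro-1-benzofuran-5-carbaldehyde | O=Cc1ccc2c(c1)[C@@H](c1cc(O)cc3c1[C@@H](c1cc(O)cc(O)c1)[C@H](c1ccc(O)cc1)O3)[C@H](c1ccc(O)cc1)O2 | target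

## Step count and least certain steps

Total: 19 steps. Longest linear sequence: 15 steps (steps 1–8, 12, 13, 15–19, from 1 to 29).

**Step 4 (key step).** The aryl anion formed after enolate addition may be protonated before it closes onto the ketone, giving plain α-arylation without insertion, or the product enolate may add to a second aryne. Fallback: a Friedel–Crafts acylation that forms only the C3a'–C3' bond. It uses neither 5 nor 6 and so sets out from no numbered compound: commercial ethyl 2-(3,5-dimethoxyphenyl)acetate F1 would be acylated with 3,5-dimethoxybenzoyl chloride F2 (SnCl4, CH2Cl2, 0 °C) at the position ortho to the acetate arm and para to a methoxy group. The fallback returns to the route at 8.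

**Step 16.** The dynamic kinetic resolution may be mismatched: the faster-reducing epimer may be the one with the opposite configuration at C3, or epimerisation may be slower than reduction, so that the relative configuration of C2 and C3 is wrong or mixed. Fallback: a thermodynamic correction of C2, setting out from 25. The antipodal catalyst RuCl(p-cymene)[(S,S)-TsDPEN] would give the (1S,2R)-carbinol F7, in which C3 is still (R). Acetal hydrolysis as in step 17 would give the (1R,2S)-fluoro aldehyde F8, and ring closure as in step 18 would give the cis-(2S,3R) aldehyde F9. Brief treatment of F9 with BF3·OEt2 in CH2Cl2 at low temperature would open the C2–O1 bond to the 4-methoxybenzylic cation and reclose it to the more stable trans ring. The fallback returns to the route at 28.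

**Step 12.** Addition of the electron-rich benzylic ylide to the planar quinone methide may show poor facial selectivity, and the ylide may be lost by sigmatropic rearrangement before it adds. Fallback: racemic annulation and resolution, setting out from 12. The achiral salt 1-[(4-methoxyphenyl)methyl]thiolan-1-ium tetrafluoroborate F5 (from thiolane, 16 and HBF4·OEt2) and Cs2CO3 would give racemic trans product, that is 20 together with its (2S,3S)-enantiomer F6. Chromatography on a chiral stationary phase would separate them. The fallback returns to the route at 20.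

**Step 19.** BBr3 may open the benzylic C2–O1 or C2'–O1' bond, and the cation may then be captured irreversibly by a neighbouring electron-rich aryl ring; cleavage of all five ethers may also be incomplete at the temperature the ring system tolerates. Fallback: nucleophilic demethylation under basic conditions, setting out from 28. Sodium ethanethiolate in DMF at the lowest effective temperature cleaves the ethers by SN2 attack at methyl without any Lewis acid; the aldehyde is masked reversibly as its thiolate adduct. The fallback arrives directly at 29.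

**Step 8.** The benzylic cation may be captured by the oxygen of the neighbouring amide instead of by sulfinate, which on work-up leads to lactonisation with loss of the amine. Fallback: use of the lactone as the quinone methide precursor, setting out from 11. Acid (TsOH·H2O, toluene) would convert 11 deliberately into the lactone 1-(3,5-dimethoxyphenyl)-8-hydroxy-6-methoxyisochroman-3-one F3. Its phenoxide should expel the carboxylate, as ortho-hydroxybenzyl esters do, and annulation with 17 and Cs2CO3 as in step 12 would give the ring B acetic acid F4. Coupling of F4 with MeNHOMe·HCl (EDC·HCl, i-Pr2NEt) returns to the route at 20.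

## Further compounds

F1 | step 4 | ethyl 2-(3,5-dimethoxyphenyl)acetate | CCOC(=O)Cc1cc(OC)cc(OC)c1
F2 | step 4 | 3,5-dimethoxybenzoyl chloride | COc1cc(cc(OC)c1)C(Cl)=O
F3 | step 8 | 1-(3,5-dimethoxyphenyl)-8-hydroxy-6-methoxyisochroman-3-one (racemic) | O=C1Cc2cc(OC)cc(O)c2C(c2cc(OC)cc(OC)c2)O1
F4 | step 8 | 2-[(2R,3R)-3-(3,5-dimethoxyphenyl)-6-methoxy-2-(4-methoxyphenyl)-2,3-dihydro-1-benzofuran-4-yl]acetic acid | OC(=O)Cc1cc(OC)cc2c1[C@@H](c1cc(OC)cc(OC)c1)[C@H](c1ccc(OC)cc1)O2
F5 | step 12 | 1-[(4-methoxyphenyl)methyl]thiolan-1-ium tetrafluoroborate | COc1ccc(C[S+]2CCCC2)cc1.F[B-](F)(F)F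
F6 | step 12 | 2-[(2S,3S)-3-(3,5-dimethoxyphenyl)-6-methoxy-2-(4-methoxyphenyl)-2,3-dihydro-1-benzofuran-4-yl]-N-methoxy-N-methylacetamide | CON(C)C(=O)Cc1cc(OC)cc2c1[C@H](c1cc(OC)cc(OC)c1)[C@@H](c1ccc(OC)cc1)O2
F7 | step 16 | (1S,2R)-2-[(2R,3R)-3-(3,5-dimethoxyphenyl)-6-methoxy-2-(4-methoxyphenyl)-2,3-dihydro-1-benzofuran-4-yl]-2-[5-(1,3-dioxolan-2-yl)-2-fluorophenyl]-1-(4-methoxyphenyl)ethan-1-ol | COc1ccc(cc1)[C@@H](O)[C@@H](c1cc(ccc1F)C1OCCO1)c1cc(OC)cc2c1[C@@H](c1cc(OC)cc(OC)c1)[C@H](c1ccc(OC)cc1)O2
F8 | step 16 | 3-[(1R,2S)-1-[(2R,3R)-3-(3,5-dimethoxyphenyl)-6-methoxy-2-(4-methoxyphenyl)-2,3-dihydro-1-benzofuran-4-yl]-2-hydroxy-2-(4-methoxyphenyl)ethyl]-4-fluorobenzaldehyde | COc1ccc(cc1)[C@@H](O)[C@@H](c1cc(C=O)ccc1F)c1cc(OC)cc2c1[C@@H](c1cc(OC)cc(OC)c1)[C@H](c1ccc(OC)cc1)O2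
F9 | step 16 | (2S,3R)-3-[(2R,3R)-3-(3,5-dimethoxyphenyl)-6-methoxy-2-(4-methoxyphenyl)-2,3-dihydro-1-benzofuran-4-yl]-2-(4-methoxyphenyl)-2,3-dihydro-1-benzofuran-5-carbaldehyde | O=Cc1ccc2c(c1)[C@@H](c1cc(OC)cc3c1[C@@H](c1cc(OC)cc(OC)c1)[C@H](c1ccc(OC)cc1)O3)[C@@H](c1ccc(OC)cc1)O2
F0 | step 19 | none | none
A1 | alternative 1 | triisopropyl({[(1R,2S)-2-[(2R,3R)-3-(3,5-dimethoxyphenyl)-6-methoxy-2-(4-methoxyphenyl)-2,3-dihydro-1-benzofuran-4-yl]-1-(4-methoxyphenyl)but-3-yn-1-yl]oxy}ethynyl)silane | C#C[C@@H](c1cc(OC)cc2c1[C@@H](c1cc(OC)cc(OC)c1)[C@H](c1ccc(OC)cc1)O2)[C@H](c1ccc(OC)cc1)OC#C[Si](C(C)C)(C(C)C)C(C)C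
A2 | alternative 1 | 3,3-diethoxyprop-1-yne | C#CC(OCC)OCC
A3 | alternative 1 | [(2R,3R)-5-(diethoxymethyl)-3-[(2R,3R)-3-(3,5-dimethoxyphenyl)-6-methoxy-2-(4-methoxyphenyl)-2,3-dihydro-1-benzofuran-4-yl]-2-(4-methoxyphenyl)-2,3-dihydro-1-benzofuran-7-yl]tri(propan-2-yl)silane | CCOC(OCC)c1cc([Si](C(C)C)(C(C)C)C(C)C)c2c(c1)[C@@H](c1cc(OC)cc3c1[C@@H](c1cc(OC)cc(OC)c1)[C@H](c1ccc(OC)cc1)O3)[C@H](c1ccc(OC)cc1)O2
A4 | alternative 2 | 3-bromo-2-[(3,5-dimethoxyphenyl)(4-methylbenzenesulfonyl)methyl]-5-methoxyphenol (racemic) | Cc1ccc(cc1)S(=O)(=O)C(c1cc(OC)cc(OC)c1)c1c(O)cc(OC)cc1Br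
A5 | alternative 2 | (2R,3R)-4-bromo-3-(3,5-dimethoxyphenyl)-6-methoxy-2-(4-methoxyphenyl)-2,3-dihydro-1-benzofuran | Brc1cc(OC)cc2c1[C@@H](c1cc(OC)cc(OC)c1)[C@H](c1ccc(OC)cc1)O2
A6 | alternative 3 | 2-[(2R,3R)-3-(3,5-dimethoxyphenyl)-6-methoxy-2-(4-methoxyphenyl)-2,3-dihydro-1-benzofuran-4-yl]acetaldehyde | O=CCc1cc(OC)cc2c1[C@@H](c1cc(OC)cc(OC)c1)[C@H](c1ccc(OC)cc1)O2
A7 | alternative 3 | 1,4-benzoquinone | O=C1C=CC(=O)C=C1
A8 | alternative 3 | (3R)-3-[(2R,3R)-3-(3,5-dimethoxyphenyl)-6-methoxy-2-(4-methoxyphenyl)-2,3-dihydro-1-benzofuran-4-yl]-2,3-dihydro-1-benzofuran-2,5-diol (anomeric mixture at C2) | Oc1ccc2c(c1)[C@@H](c1cc(OC)cc3c1[C@@H](c1cc(OC)cc(OC)c1)[C@H](c1ccc(OC)cc1)O3)C(O)O2
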